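In the benzene ring of the chroman, O1 (on C8a) and C4 (on C4a) occupy adjacent carbons, para and meta to the C6 carboxyl: the imprint of a nucleophile and an electrophile added across a 4-carboxy aryne. Everything rests on that disconnection. In one operation a tertiary alkoxide adds to the aryne (O1–C8a) and the resulting C4a carbanion opens the neighbouring terminal oxirane at its CH2 (C4–C4a), closing the dihydropyran ring with C2 and C3 already set. The precursors are (R,R)-1,2-epoxynerolidol, held as its trimethylsilyl ether, and an o-silylaryl triflate carrying the carboxyl as tert-butyl ester; fluoride unmasks both.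

Key step: step 9

Remark on the chemistry: the target SMILES decodes as (2R,3R), with the 3-OH cis to the homogeranyl chain and trans to the 2-methyl group. Chroman numbering (O1, C2, C3, C4, C4a, C5–C8, C8a) is used for all intermediates.

Design remark: a stoichiometric free epoxy alkoxide is open to Payne migration and to acyl attack on a small ester, and a methyl ester does not tolerate butyllithium. The tertiary OH therefore enters the key step as its Me3Si ether, the carboxyl travels as the tert-butyl ester, and the key-step medium holds no acidic O–H or C–H.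

Step 1
Reactants: 1 methyl vinyl ketone (but-3-en-2-one)
Product: 2 rac-1-(oxiran-2-yl)ethanone
Conditions: 30% aq H2O2, cat. NaOH, H2O, 0–5 °C; CH2Cl2 extraction, distillation
Reagents that add atoms: hydrogen peroxide, OO
Why: Weitz–Scheffer nucleophilic epoxidation, in which hydroperoxide adds conjugately to the enone and the enolate closes the oxirane with loss of hydroxide; the racemate is what the next step needs.

Step 2
Reactants: 2 rac-1-(oxiran-2-yl)ethanone
Product: 3 (R)-1-(oxiran-2-yl)ethanone
Conditions: (S,S)-(salen)Co(OAc) (1 mol %; salen = dianion of N,N'-bis(3,5-di-tert-butylsalicylidene)cyclohexane-1,2-diamine), H2O (0.55 equiv), THF, 0 °C → rt; vacuum transfer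
Reagents that add atoms: none
Why: Hydrolytic kinetic resolution of a terminal epoxide bearing a carbonyl group, a known substrate class, in which the (S,S) catalyst hydrolyses the S enantiomer at its CH2 and leaves the R epoxide, whose stereocentre becomes C3 of the target.

Step 3
Reactants: 4 thioanisole; 5 geranyl bromide
Product: 7 homogeranyl phenyl sulfide [(3E)-4,8-dimethylnona-3,7-dien-1-yl phenyl sulfide], via (phenylthio)methyllithium 6 (not isolated)
Conditions: 4, n-BuLi, DABCO, THF, 0 °C; then 5, −78 °C → rt
Reagents that add atoms: none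
Why: SN2 alkylation of a sulfur-stabilised carbanion at the unhindered primary allylic CH2, which adds the one missing carbon and leaves the E alkene untouched.

Step 4
Reactants: 7 homogeranyl phenyl sulfide
Product: 9 homogeranyl iodide [(3E)-1-iodo-4,8-dimethylnona-3,7-diene], via methyl(phenyl)sulfonium iodide 8 (not isolated)
Conditions: MeI (excess), NaI, DMF, 75 °C
Reagents that add atoms: methyl iodide, CI; sodium iodide, [Na+].[I-] (shared iodide pool)
Why: Sulfide-to-iodide exchange by S-methylation followed by SN2 displacement, in which iodide attack at the methyl group only regenerates the reactants, so the primary chain carbon is drained irreversibly to the iodide.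

Step 5
Reactants: 9 homogeranyl iodide; 3 (R)-1-(oxiran-2-yl)ethanone
Product: 12 (2R,5E)-6,10-dimethyl-2-[(2R)-oxiran-2-yl]undeca-5,9-dien-2-ol, via homogeranylmagnesium iodide 10 (not isolated), via iodomagnesium alkoxide 11 (not isolated)
Conditions: 9, Mg turnings, Et2O, reflux; solution added to 3, Et2O–CH2Cl2, −78 °C; H2O quench at −78 °C
Reagents that add atoms: none
Why: Grignard addition under the Cram chelate model, in which Mg bridges the carbonyl and oxirane oxygens and holds them syn, so the chain enters from the face of the oxirane H rather than its CH2 and sets the carbinol (future C2) as R, while carbonyl addition at −78 °C outruns epoxide opening.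

Step 6
Reactants: 12 epoxy alcohol
Product: 13 trimethylsilyl ether of 12
Conditions: N-(trimethylsilyl)imidazole, CH2Cl2, rt; filtration through Et3N-deactivated silica
Reagents that add atoms: N-(trimethylsilyl)imidazole, C[Si](C)(C)n1ccnc1
Why: O-silylation of a hindered tertiary alcohol by a strong neutral silyl donor, which meets neither acid nor alkoxide, so the oxirane and both stereocentres stay as they are.

Step 7
Reactants: 14 tert-butyl 4-hydroxybenzoate
Product: 15 tert-butyl 3-bromo-4-hydroxybenzoate
Conditions: NBS (1.0 equiv), MeCN, 0 °C → rt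
Reagents that add atoms: N-bromosuccinimide, O=C1CCC(=O)N1Br
Why: Electrophilic aromatic bromination directed ortho by the phenol (para is blocked by the ester), with one equivalent stopping at the monobromide because the first bromine deactivates the ring.

Step 8
Reactants: 15 tert-butyl 3-bromo-4-hydroxybenzoate
Product: 19 tert-butyl 4-(trifluoromethylsulfonyloxy)-3-(trimethylsilyl)benzoate, via aryl trimethylsilyl ether 16 (not isolated), via aryllithium 17 (not isolated), via lithium 2-silylphenoxide 18 (not isolated)
Conditions: HMDS, THF, reflux, then evaporation; n-BuLi, THF, −100 °C; Tf2O, −100 °C → rt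
Reagents that add atoms: hexamethyldisilazane, C[Si](C)(C)N[Si](C)(C)C; triflic anhydride, O=S(=O)(C(F)(F)F)OS(=O)(=O)C(F)(F)F
Why: Standard one-pot entry to o-silylaryl triflates (O-silylation, Br/Li exchange, retro-Brook O→C silyl shift, triflation), in which exchange at −100 °C is faster than attack on the hindered tert-butyl ester and the silyl shift is intramolecular.

Step 9
Reactants: 13 trimethylsilyl ether of the epoxy alcohol; 19 silyl triflate
Product: 24 tert-butyl ester of the target, via potassium epoxy alkoxide 20 (not isolated), via aryne 21 (not isolated), via C4a aryl anion 22 (not isolated), via potassium C3 alkoxide 23 (not isolated)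
Conditions: 13 (1 equiv), 19 (1.3 equiv), spray-dried KF (4 equiv), 18-crown-6 (4 equiv), THF (0.03 M), −20 °C → rt; then H2O
Reagents that add atoms: none
Why: Proposed new method: dry fluoride takes Me3Si off both partners, so aryne 21 and alkoxide 20 appear side by side in a medium without acidic protons; 20 adds to the aryne carbon para to CO2tBu (O1–C8a), the charge lands on the meta carbon C4a where the field effect of the ester stabilises it best, and carbanion 22 attacks the oxirane CH2 from the rear (C4–C4a) to release alkoxide 23. The closest known reaction types are aryne annulations in which the aryl anion left by an oxygen nucleophile is caught by a tethered ester or enone (xanthone and xanthene syntheses) and Parham cyclisations of o-metallated aryl glycidyl ethers onto their epoxide, but their combination on an epoxy alkoxide has not been shown. The dihydropyran ring O1–C2–C3–C4–C4a–C8a closes in the 6-endo-tet mode. No stereocentre is created and neither the C2–O nor the C3–O bond is touched, so 2R and 3R pass unchanged from 13 into 24. The step needs para rather than meta addition (only a modest inductive bias, so the 7-carboxylate isomer must be removed by chromatography), opening at CH2 rather than 5-exo attack at C3 (disfavoured because C3 adjoins fully substituted C2, a neopentyl-type site) and aryne capture before the Payne shift of 20 (a first-order leak kept small because the silyl ether holds free alkoxide low and the medium is aprotic and cold). The tert-butyl ester keeps alkoxides and carbanion 22 away from the carboxyl carbon, and high dilution favours ring closure over intermolecular quenching.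

Step 10
Reactants: 24 tert-butyl ester of the target
Product: 26 target, via potassium carboxylate 25 (not isolated)
Conditions: powdered KOH (excess), THF, rt; then 1 M HCl, 0 °C, to pH 3, EtOAc
Reagents that add atoms: potassium hydroxide, [K+].[OH-]
Why: BAC2 saponification of a tert-butyl benzoate by poorly solvated hydroxide in THF, a base-only cleavage that spares the trisubstituted alkenes, the tertiary alkyl aryl ether and both stereocentres.

Compound list
1 | methyl vinyl ketone | CC(=O)C=C | starting material
2 | rac-1-(oxiran-2-yl)ethanone | CC(=O)C1CO1 | intermediate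
3 | (R)-1-(oxiran-2-yl)ethanone | CC(=O)[C@H]1CO1 | intermediate
4 | thioanisole | CSc1ccccc1 | starting material
5 | geranyl bromide | CC(C)=CCC/C(C)=C/CBr | starting material
6 | (phenylthio)methyllithium | [Li]CSc1ccccc1 | intermediate
7 | (3E)-4,8-dimethylnona-3,7-dien-1-yl phenyl sulfide | CC(C)=CCC/C(C)=C/CCSc1ccccc1 | intermediate
8 | [(3E)-4,8-dimethylnona-3,7-dien-1-yl](methyl)(phenyl)sulfonium iodide | CC(C)=CCC/C(C)=C/CC[S+](C)c1ccccc1.[I-] | intermediate
9 | (3E)-1-iodo-4,8-dimethylnona-3,7-diene (homogeranyl iodide) | CC(C)=CCC/C(C)=C/CCI | intermediate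
10 | homogeranylmagnesium iodide | CC(C)=CCC/C(C)=C/CC[Mg]I | intermediate
11 | iodomagnesium alkoxide of 12 | CC(C)=CCC/C(C)=C/CC[C@@](C)(O[Mg]I)[C@H]1CO1 | intermediate
12 | (2R,5E)-6,10-dimethyl-2-[(2R)-oxiran-2-yl]undeca-5,9-dien-2-ol | CC(C)=CCC/C(C)=C/CC[C@@](C)(O)[C@H]1CO1 | intermediate
13 | {[(2R,5E)-6,10-dimethyl-2-[(2R)-oxiran-2-yl]undeca-5,9-dien-2-yl]oxy}trimethylsilane | CC(C)=CCC/C(C)=C/CC[C@@](C)(O[Si](C)(C)C)[C@H]1CO1 | intermediate
14 | tert-butyl 4-hydroxybenzoate | CC(C)(C)OC(=O)c1ccc(O)cc1 | starting material
15 | tert-butyl 3-bromo-4-hydroxybenzoate | CC(C)(C)OC(=O)c1ccc(O)c(Br)c1 | intermediate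
16 | tert-butyl 3-bromo-4-(trimethylsilyloxy)benzoate | CC(C)(C)OC(=O)c1ccc(O[Si](C)(C)C)c(Br)c1 | intermediate
17 | tert-butyl 3-lithio-4-(trimethylsilyloxy)benzoate | CC(C)(C)OC(=O)c1ccc(O[Si](C)(C)C)c([Li])c1 | intermediate
18 | lithium 4-(tert-butoxycarbonyl)-2-(trimethylsilyl)phenoxide | CC(C)(C)OC(=O)c1ccc([O-])c([Si](C)(C)C)c1.[Li+] | intermediate
19 | tert-butyl 4-(trifluoromethylsulfonyloxy)-3-(trimethylsilyl)benzoate | CC(C)(C)OC(=O)c1ccc(OS(=O)(=O)C(F)(F)F)c([Si](C)(C)C)c1 | intermediate
20 | potassium (2R,5E)-6,10-dimethyl-2-[(2R)-oxiran-2-yl]undeca-5,9-dien-2-olate | CC(C)=CCC/C(C)=C/CC[C@@](C)([O-])[C@H]1CO1.[K+] | intermediate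
21 | tert-butyl 3,4-didehydrobenzoate (aryne) | CC(C)(C)OC(=O)C1=CC#CC=C1 | intermediate
22 | potassium aryl anion: tert-butyl 4-{[(2R,5E)-6,10-dimethyl-2-[(2R)-oxiran-2-yl]undeca-5,9-dien-2-yl]oxy}benzoate metallated at C3 of the benzoate (C4a) | CC(C)=CCC/C(C)=C/CC[C@@](C)(Oc1ccc(C(=O)OC(C)(C)C)c[c-]1)[C@H]2CO2.[K+] | intermediate
23 | potassium C3 alkoxide of 24 | CC(C)=CCC/C(C)=C/CC[C@@]1(C)Oc2ccc(C(=O)OC(C)(C)C)cc2C[C@H]1[O-].[K+] | intermediate
24 | tert-butyl (2R,3R)-2-[(3E)-4,8-dimethylnona-3,7-dien-1-yl]-3-hydroxy-2-methyl-3,4-dihydro-2H-chromene-6-carboxylate | CC(C)=CCC/C(C)=C/CC[C@@]1(C)Oc2ccc(C(=O)OC(C)(C)C)cc2C[C@H]1O | intermediate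
25 | potassium salt of 26 | CC(C)=CCC/C(C)=C/CC[C@@]1(C)Oc2ccc(C(=O)[O-])cc2C[C@H]1O.[K+] | intermediate
26 | (2R,3R)-2-[(3E)-4,8-dimethylnona-3,7-dien-1-yl]-3-hydroxy-2-methyl-3,4-dihydro-2H-chromene-6-carboxylic acid | CC(C)=CCC/C(C)=C/CC[C@@]1(C)Oc2ccc(C(=O)O)cc2C[C@H]1O | target

Total step count: 10. Longest linear sequence: 6 steps (3, 4, 5, 6, 9, 10).

Steps most likely to fail

1. Step 9.
- What may go wrong:
  - The oxirane may migrate along the chain (Payne shift) before the alkoxide meets the aryne.
  - The alkoxide may add at the aryne carbon meta to the ester.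
  - The C4a carbanion may capture a proton before it cyclises.
  - The carbanion may open the oxirane in the 5-exo mode.
  - The released C3 alkoxide may be arylated further.
- Fallback: it uses known reactions only, makes the two bonds one at a time in the reverse order, sets out from 13 and returns at 24.
  - Commercial tert-butyl 3-bromo-4-fluorobenzoate (CC(C)(C)OC(=O)c1ccc(F)c(Br)c1) undergoes Br/Mg exchange with iPrMgCl·LiCl (THF, −20 °C).
  - With CuI (10 mol %) the arylmagnesium opens the oxirane of 13 at its CH2 (C4–C4a). Citric acid in MeOH on work-up removes the silyl group to give tert-butyl 3-[(2R,3R,6E)-2,3-dihydroxy-3,7,11-trimethyldodeca-6,10-dien-1-yl]-4-fluorobenzoate F1.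
  - Only the secondary OH is etherified with 4-methoxybenzyl trichloroacetimidate (cat. La(OTf)3, toluene). This gives tert-butyl 4-fluoro-3-[(2R,3R,6E)-3-hydroxy-2-(4-methoxybenzyloxy)-3,7,11-trimethyldodeca-6,10-dien-1-yl]benzoate F2. The group does not migrate and blocks the competing five-membered closure.
  - KH in THF–DMF closes O1–C8a by intramolecular SNAr at the fluorine-bearing carbon para to the ester, without touching the C2–O bond. The product is the 3-O-(4-methoxybenzyl) ether F3 of the target's tert-butyl ester.
  - DDQ (CH2Cl2–pH 7 buffer) then returns to 24.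

2. Step 5.
- What may go wrong:
  - Facial selectivity may be poor if the weakly basic oxirane oxygen does not hold the chelate.
  - The methyl ketone may be enolised.
  - Magnesium halide may open the oxirane.
- Fallback: the oxirane is replaced by a strongly chelating acetonide and rebuilt afterwards. It sets out from 9 and returns at 12.
  - Commercial methyl (R)-2,2-dimethyl-1,3-dioxolane-4-carboxylate (COC(=O)[C@H]1COC(C)(C)O1) is converted with MeONHMe·HCl and iPrMgCl into (4R)-N-methoxy-N,2,2-trimethyl-1,3-dioxolane-4-carboxamide F4.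
  - MeMgBr converts F4 into 1-[(4R)-2,2-dimethyl-1,3-dioxolan-4-yl]ethanone F5.
  - The Grignard reagent made from 9 adds to F5 (Et2O, −78 °C) under α-alkoxy Cram chelate control, with the same facial sense. This gives (2R,5E)-2-[(4R)-2,2-dimethyl-1,3-dioxolan-4-yl]-6,10-dimethylundeca-5,9-dien-2-ol F6.
  - Aqueous AcOH gives (2R,3R,6E)-3,7,11-trimethyldodeca-6,10-diene-1,2,3-triol F7.
  - TsCl, Et3N and cat. Bu2SnO give (2R,3R,6E)-2,3-dihydroxy-3,7,11-trimethyldodeca-6,10-dien-1-yl 4-methylbenzenesulfonate F8.
  - K2CO3 in MeOH at 0 °C closes the terminal oxirane with retention at the secondary carbon and gives 12.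

3. Step 8.
- What may go wrong:
  - Butyllithium or the aryllithium may attack the ester.
  - The silyl migration may be incomplete before triflation.
- Fallback: silicon is brought in by cross-coupling and no organolithium is used. It sets out from 15 and returns at 19.
  - BnBr and K2CO3 in DMF give tert-butyl 4-(benzyloxy)-3-bromobenzoate F9.
  - Palladium-catalysed silylation with hexamethyldisilane (Pd2(dba)3, 2-(di-tert-butylphosphino)biphenyl, LiOAc, dioxane, 100 °C) gives tert-butyl 4-(benzyloxy)-3-(trimethylsilyl)benzoate F10.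
  - Hydrogenolysis (H2, Pd/C, EtOAc) gives tert-butyl 4-hydroxy-3-(trimethylsilyl)benzoate F11.
  - Tf2O and pyridine (CH2Cl2, 0 °C) give 19.

Further compounds
F1 | step 9 | tert-butyl 3-[(2R,3R,6E)-2,3-dihydroxy-3,7,11-trimethyldodeca-6,10-dien-1-yl]-4-fluorobenzoate | CC(C)=CCC/C(C)=C/CC[C@@](C)(O)[C@H](O)Cc1cc(C(=O)OC(C)(C)C)ccc1F
F2 | step 9 | tert-butyl 4-fluoro-3-[(2R,3R,6E)-3-hydroxy-2-(4-methoxybenzyloxy)-3,7,11-trimethyldodeca-6,10-dien-1-yl]benzoate | CC(C)=CCC/C(C)=C/CC[C@@](C)(O)[C@H](OCc1ccc(OC)cc1)Cc1cc(C(=O)OC(C)(C)C)ccc1F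
F3 | step 9 | 3-O-(4-methoxybenzyl) ether of the target's tert-butyl ester | CC(C)=CCC/C(C)=C/CC[C@@]1(C)Oc2ccc(C(=O)OC(C)(C)C)cc2C[C@H]1OCc3ccc(OC)cc3
F4 | step 5 | (4R)-N-methoxy-N,2,2-trimethyl-1,3-dioxolane-4-carboxamide | CON(C)C(=O)[C@H]1COC(C)(C)O1
F5 | step 5 | 1-[(4R)-2,2-dimethyl-1,3-dioxolan-4-yl]ethanone | CC(=O)[C@H]1COC(C)(C)O1
F6 | step 5 | (2R,5E)-2-[(4R)-2,2-dimethyl-1,3-dioxolan-4-yl]-6,10-dimethylundeca-5,9-dien-2-ol | CC(C)=CCC/C(C)=C/CC[C@@](C)(O)[C@H]1COC(C)(C)O1
F7 | step 5 | (2R,3R,6E)-3,7,11-trimethyldodeca-6,10-diene-1,2,3-triol | CC(C)=CCC/C(C)=C/CC[C@@](C)(O)[C@H](O)CO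
F8 | step 5 | (2R,3R,6E)-2,3-dihydroxy-3,7,11-trimethyldodeca-6,10-dien-1-yl 4-methylbenzenesulfonate | CC(C)=CCC/C(C)=C/CC[C@@](C)(O)[C@H](O)COS(=O)(=O)c1ccc(C)cc1
F9 | step 8 | tert-butyl 4-(benzyloxy)-3-bromobenzoate | CC(C)(C)OC(=O)c1ccc(OCc2ccccc2)c(Br)c1
F10 | step 8 | tert-butyl 4-(benzyloxy)-3-(trimethylsilyl)benzoate | CC(C)(C)OC(=O)c1ccc(OCc2ccccc2)c([Si](C)(C)C)c1
F11 | step 8 | tert-butyl 4-hydroxy-3-(trimethylsilyl)benzoate | CC(C)(C)OC(=O)c1ccc(O)c([Si](C)(C)C)c1
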